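The 1,2-dioxan-3-ol ring is cut into three pieces: C3 and C4 from an α-methyl β-keto ester, C5 and C6 from a 1,1-disubstituted alkene, O1 and O2 from dioxygen. This exploits C4 lying next to the masked C3 ketone, with the fully substituted peroxide carbon C6 two atoms further on. A temporary ester makes the C4 hydrogen the only doubly activated one. Catalytic Mn(OAc)3 in air then forms three bonds (C4 to C5, C6 to O1, O2 to C3) and closes the ring. The precursors are a trimethylsilylethyl 2-methyl-3-oxopentanoate bearing a C1 silyl ether and a citronellal-derived alkene. Decarboxylation and C1 oxidation finish.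

Key step: step 12

Atom labels: ring O1, O2, C3, C4, C5, C6. C2/C1 are the CH2CO2H arm on C3. C7 and C8 are the first two carbons of the side chain on C6.
Remark on the structure: eight CH2 groups lie between C8 and the phenyl ring, so the alkene partner is a 12-phenyldodec-1-ene (C20H32). (R)-Citronellal maps onto C8 with the same spatial arrangement and the same R descriptor.
Remark on the ring: the target is (3S,4R,6S,8R). In the chair, the C6 side chain and the C4 methyl are equatorial and the C3 hydroxyl is axial (anomeric). C3 therefore follows C4 by ring–chain tautomerism.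
Assumption: (R)-citronellal of high enantiomeric purity is used, because its enantiomeric purity passes unchanged into the target.

Step 1
Reactants: 1 (5-bromopentyl)benzene
Product: 2 triphenyl(5-phenylpentyl)phosphonium bromide
Conditions: PPh3 (1.1 equiv), MeCN, reflux
Reagents that add atoms: triphenylphosphine, c1ccc(cc1)P(c1ccccc1)c1ccccc1
Why: SN2 quaternisation of PPh3 by an unhindered primary bromide should give the crystalline Wittig salt.

Step 2
Reactants: 3 (R)-citronellal
Product: 4 (4R)-4,8-dimethylnon-7-en-2-ol (both carbinol epimers)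
Conditions: MeMgBr, Et2O, 0 °C; aq NH4Cl
Reagents that add atoms: methylmagnesium bromide, C[Mg]Br
Why: Grignard addition to the aldehyde leaves the trisubstituted alkene and the non-enolisable β-stereocentre (future C8) untouched, and the new carbinol centre forms as both epimers, which does not matter because step 6 removes it.

Step 3
Reactants: 4 (4R)-4,8-dimethylnon-7-en-2-ol
Product: 6 (4R)-6-hydroxy-4-methylheptanal, via secondary ozonide 5 (not isolated)
Conditions: O3, CH2Cl2, −78 °C; then Me2S, −78 → 23 °C
Reagents that add atoms: ozone, [O-][O+]=O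
Why: Ozonolysis with reductive work-up cleaves the only C=C bond, while the secondary alcohol is inert to O3 at −78 °C and too remote (seven-membered lactol) to tie up the aldehyde.

Step 4
Reactants: 2 triphenyl(5-phenylpentyl)phosphonium bromide; 6 (4R)-6-hydroxy-4-methylheptanal
Product: 8 (4R,7Z)-4-methyl-12-phenyldodec-7-en-2-ol, via phosphonium ylide 7 (not isolated)
Conditions: 2 (2 equiv), NaHMDS (1.9 equiv), THF, 0 °C; then 6, −78 → 23 °C
Reagents that add atoms: none
Why: Wittig olefination with a non-stabilised ylide joins the five-carbon phenylpentyl unit to the three-carbon aldehyde arm (the eight carbons between C8 and phenyl); excess ylide covers the free hydroxyl, and the alkene geometry is irrelevant because it is hydrogenated next.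

Step 5
Reactants: 8 (4R,7Z)-4-methyl-12-phenyldodec-7-en-2-ol
Product: 9 (4R)-4-methyl-12-phenyldodecan-2-ol
Conditions: H2 (1 atm), 10% Pd/C, EtOAc, 23 °C
Reagents that add atoms: none
Why: Heterogeneous catalytic hydrogenation saturates the disubstituted alkene under conditions that leave the arene, the alcohol and the stereocentre alone.

Step 6
Reactants: 9 (4R)-4-methyl-12-phenyldodecan-2-ol
Product: 10 (4R)-4-methyl-12-phenyldodecan-2-one
Conditions: Dess–Martin periodinane, CH2Cl2, 23 °C
Reagents that add atoms: none
Why: Dess–Martin oxidation merges both carbinol epimers into one methyl ketone under neutral conditions, and the stereocentre is β to the carbonyl and cannot epimerise.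

Step 7
Reactants: 10 (4R)-4-methyl-12-phenyldodecan-2-one
Product: 11 (4R)-2,4-dimethyl-12-phenyldodec-1-ene
Conditions: MePPh3Br, KOtBu, THF, 0 → 23 °C
Reagents that add atoms: methyltriphenylphosphonium bromide, [Br-].C[P+](c1ccccc1)(c1ccccc1)c1ccccc1
Why: Wittig methylenation of an unhindered methyl ketone delivers the 1,1-disubstituted alkene (future C5=C6) at a fixed position, without double-bond migration.

Step 8
Reactants: 12 propane-1,3-diol
Product: 13 3-[(tert-butyldiphenylsilyl)oxy]propan-1-ol
Conditions: 12 (4 equiv), TBDPSCl (1 equiv), imidazole, DMF, 0 → 23 °C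
Reagents that add atoms: tert-butyl(chloro)diphenylsilane, CC(C)(C)[Si](Cl)(c1ccccc1)c1ccccc1
Why: Imidazole-promoted silyl ether formation with the cheap, water-soluble diol in excess should stop at the monoether, and TBDPS is chosen because it withstands AcOH in step 12 and falls to fluoride in step 13.

Step 9
Reactants: 13 3-[(tert-butyldiphenylsilyl)oxy]propan-1-ol
Product: 15 3-[(tert-butyldiphenylsilyl)oxy]propanoic acid, via silyloxy aldehyde 14 (not isolated)
Conditions: TEMPO (10 mol %), PhI(OAc)2 (2.2 equiv), MeCN/H2O 1:1, 23 °C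
Reagents that add atoms: water, O
Why: Nitroxyl-catalysed oxidation with PhI(OAc)2 takes the primary alcohol through the aldehyde hydrate to the acid in a weakly acidic medium that the TBDPS ether tolerates.

Step 10
Reactants: 16 2,2,5-trimethyl-1,3-dioxane-4,6-dione (methyl Meldrum's acid); 17 2-(trimethylsilyl)ethanol
Product: 18 2-methyl-3-oxo-3-[2-(trimethylsilyl)ethoxy]propanoic acid (racemic)
Conditions: PhMe, 100 °C
Reagents that add atoms: none
Why: Thermal alcoholysis of a Meldrum's acid derivative opens the dioxanedione with loss of acetone to the malonic half ester, which already carries the future C4 methyl group and so makes a later enolate methylation, with its risk of double alkylation, unnecessary.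

Step 11
Reactants: 15 3-[(tert-butyldiphenylsilyl)oxy]propanoic acid; 18 2-methyl-3-oxo-3-[2-(trimethylsilyl)ethoxy]propanoic acid
Product: 20 2-(trimethylsilyl)ethyl 5-[(tert-butyldiphenylsilyl)oxy]-2-methyl-3-oxopentanoate (racemic), via acyl imidazolide 19 (not isolated)
Conditions: 15, CDI, THF, 23 °C; then 18, MgCl2, Et3N, MeCN, 23 → 40 °C; 1 M HCl
Reagents that add atoms: 1,1'-carbonyldiimidazole, O=C(n1ccnc1)n1ccnc1 (imidazolyl group of 19 only)
Why: Masamune–Brooks homologation, in which the magnesium enolate of half ester 18 is C-acylated by imidazolide 19 and loses CO2, gives the α-methyl β-keto ester directly under conditions too mild for β-elimination of the silyloxy group; C4 is racemic, which is irrelevant because it becomes a radical.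

Step 12
Reactants: 11 (4R)-2,4-dimethyl-12-phenyldodec-1-ene; 20 2-(trimethylsilyl)ethyl 5-[(tert-butyldiphenylsilyl)oxy]-2-methyl-3-oxopentanoate
Product: 22 2-(trimethylsilyl)ethyl (6S)-3-{2-[(tert-butyldiphenylsilyl)oxy]ethyl}-3-hydroxy-4,6-dimethyl-6-[(2R)-2-methyl-10-phenyldecyl]-1,2-dioxane-4-carboxylate (6S drawn; 6R epimer co-formed; C3/C4 unassigned), via open-chain hydroperoxide 21 (not isolated)
Conditions: Mn(OAc)3·2H2O (0.2 equiv), dry air (1 atm), AcOH (0.5 M in 11), 23 °C; 20 (2 equiv)
Reagents that add atoms: dioxygen, O=O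
Why: Mn(OAc)3 binds 20 as its enolate and oxidises it by inner-sphere electron transfer to the electrophilic tertiary C4 radical, which adds to the unsubstituted CH2 terminus (C5) of electron-rich alkene 11; the tertiary C6 radical is captured by O2 at close to the diffusion limit, and divalent manganese reduces the peroxyl radical to hydroperoxide 21 while regenerating the trivalent oxidant, so the metal is needed only in catalytic amount. The closest known reaction type is the manganese triacetate-mediated aerobic annulation of 1,3-dicarbonyl compounds with 1,1-disubstituted alkenes to 1,2-dioxan-3-ols, established for β-keto esters, for 2-alkylated dicarbonyls and, less efficiently than for aryl alkenes, for 2-alkyl-1-alkenes. The single ring closes by reversible 6-exo-trig addition of the terminal hydroperoxide oxygen O2 to the C3 ketone. C6 arises from a planar acyclic radical whose faces the C8 methyl group cannot differentiate, so both C6 epimers are expected and carried on; quaternary C4 is likewise uncontrolled but is erased in step 13, and C3 settles under thermodynamic (anomeric) control through ring–chain tautomerism. The site selectivity that is needed comes from the temporary ester, since only the C4 hydrogen lies between two carbonyl groups while C2 is activated once and C1 is parked as a silyl ether; the regiochemistry of addition follows from polarity matching and formation of the more substituted radical. The two real competitors, oxidation of the C6 radical to the cation by trivalent manganese and direct oxygenation of the C4 radical, are held back by a low metal loading, room temperature, air instead of pure O2 and a concentrated solution with 20 in excess.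

Step 13
Reactants: 22 2-(trimethylsilyl)ethyl 1,2-dioxan-3-ol-4-carboxylate (diastereomer mixture from step 12)
Product: 24 (3S,4R,6S)-3-(2-hydroxyethyl)-4,6-dimethyl-6-[(2R)-2-methyl-10-phenyldecyl]-1,2-dioxan-3-ol, via C4 carboxylic acid 23 (not isolated)
Conditions: TBAF (4 equiv), AcOH (2 equiv), THF, 0 → 23 °C; 10% aq citric acid, EtOAc, 23 °C; SiO2, then preparative HPLC (diastereomer separation)
Reagents that add atoms: none
Why: Fluoride-induced fragmentation of the 2-(trimethylsilyl)ethyl ester and Si–O cleavage free C1–OH and the C4 carboxylate, which loses CO2 through the ring-opened β-keto form (fluoride-triggered dealkoxycarbonylation of a β-keto ester); C4 is set by protonation of the enol and stays epimerisable, so the C3/C4 pair relaxes to equatorial methyl and axial anomeric hydroxyl as in the target, whereas the C4/C6 relation is only weakly biased (CH3 versus CH2R on C6) and the C6/C8 relation not at all, hence the chromatographic separation.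

Step 14
Reactants: 24 (3S,4R,6S)-3-(2-hydroxyethyl)-4,6-dimethyl-6-[(2R)-2-methyl-10-phenyldecyl]-1,2-dioxan-3-ol
Product: 26 2-{(3S,4R,6S)-3-hydroxy-4,6-dimethyl-6-[(2R)-2-methyl-10-phenyldecyl]-1,2-dioxan-3-yl}acetic acid (target), via peroxyhemiketal aldehyde 25 (not isolated)
Conditions: TEMPO (20 mol %), PhI(OAc)2 (2.2 equiv), MeCN/H2O 1:1, 0 → 23 °C; cold work-up
Reagents that add atoms: water, O
Why: The nitroxyl-catalysed oxidation with PhI(OAc)2 acts only on the primary alcohol (the C3 hydroxyl is tertiary, the O–O bond and the arene are inert), passes through aldehyde 25 and its hydrate, and runs at or below room temperature in a weakly acidic medium in which the masked β-keto acid should neither lose CO2 nor epimerise at C4.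

Compound list
1 | (5-bromopentyl)benzene | BrCCCCCc1ccccc1 | starting material
2 | triphenyl(5-phenylpentyl)phosphonium bromide | [Br-].c1ccccc1CCCCC[P+](c1ccccc1)(c1ccccc1)c1ccccc1 | intermediate
3 | (R)-citronellal, (3R)-3,7-dimethyloct-6-enal | C[C@H](CCC=C(C)C)CC=O | starting material
4 | (4R)-4,8-dimethylnon-7-en-2-ol (both C2 epimers) | C[C@H](CCC=C(C)C)CC(C)O | intermediate
5 | (4R)-6-(5,5-dimethyl-1,2,4-trioxolan-3-yl)-4-methylhexan-2-ol (secondary ozonide) | C[C@H](CCC1OOC(C)(C)O1)CC(C)O | intermediate
6 | (4R)-6-hydroxy-4-methylheptanal | C[C@H](CCC=O)CC(C)O | intermediate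
7 | triphenyl(5-phenylpentylidene)phosphorane | c1ccccc1CCCCC=P(c1ccccc1)(c1ccccc1)c1ccccc1 | intermediate
8 | (4R,7Z)-4-methyl-12-phenyldodec-7-en-2-ol | C[C@H](CC/C=C\CCCCc1ccccc1)CC(C)O | intermediate
9 | (4R)-4-methyl-12-phenyldodecan-2-ol | C[C@H](CCCCCCCCc1ccccc1)CC(C)O | intermediate
10 | (4R)-4-methyl-12-phenyldodecan-2-one | C[C@H](CCCCCCCCc1ccccc1)CC(C)=O | intermediate
11 | (4R)-2,4-dimethyl-12-phenyldodec-1-ene | C[C@H](CCCCCCCCc1ccccc1)CC(C)=C | intermediate
12 | propane-1,3-diol | OCCCO | starting material
13 | 3-[(tert-butyldiphenylsilyl)oxy]propan-1-ol | OCCCO[Si](c1ccccc1)(c1ccccc1)C(C)(C)C | intermediate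
14 | 3-[(tert-butyldiphenylsilyl)oxy]propanal | O=CCCO[Si](c1ccccc1)(c1ccccc1)C(C)(C)C | intermediate
15 | 3-[(tert-butyldiphenylsilyl)oxy]propanoic acid | OC(=O)CCO[Si](c1ccccc1)(c1ccccc1)C(C)(C)C | intermediate
16 | 2,2,5-trimethyl-1,3-dioxane-4,6-dione | CC1C(=O)OC(C)(C)OC1=O | starting material
17 | 2-(trimethylsilyl)ethanol | C[Si](C)(C)CCO | starting material
18 | 2-methyl-3-oxo-3-[2-(trimethylsilyl)ethoxy]propanoic acid (racemic) | CC(C(=O)O)C(=O)OCC[Si](C)(C)C | intermediate
19 | 3-[(tert-butyldiphenylsilyl)oxy]-1-(imidazol-1-yl)propan-1-one | O=C(CCO[Si](c1ccccc1)(c1ccccc1)C(C)(C)C)n1ccnc1 | intermediate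
20 | 2-(trimethylsilyl)ethyl 5-[(tert-butyldiphenylsilyl)oxy]-2-methyl-3-oxopentanoate (racemic) | CC(C(=O)OCC[Si](C)(C)C)C(=O)CCO[Si](c1ccccc1)(c1ccccc1)C(C)(C)C | intermediate
21 | open-chain C6 hydroperoxide of the C3 keto ester (6S drawn, 6R co-formed, C4 unassigned) | C[C@H](CCCCCCCCc1ccccc1)C[C@@](OO)(C)CC(C)(C(=O)OCC[Si](C)(C)C)C(=O)CCO[Si](c1ccccc1)(c1ccccc1)C(C)(C)C | intermediate
22 | 2-(trimethylsilyl)ethyl (6S)-3-{2-[(tert-butyldiphenylsilyl)oxy]ethyl}-3-hydroxy-4,6-dimethyl-6-[(2R)-2-methyl-10-phenyldecyl]-1,2-dioxane-4-carboxylate (6S drawn, 6R co-formed, C3/C4 unassigned) | C[C@H](CCCCCCCCc1ccccc1)C[C@@]1(C)CC(C)(C(=O)OCC[Si](C)(C)C)C(O)(CCO[Si](c2ccccc2)(c2ccccc2)C(C)(C)C)OO1 | intermediate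
23 | (6S)-3-hydroxy-3-(2-hydroxyethyl)-4,6-dimethyl-6-[(2R)-2-methyl-10-phenyldecyl]-1,2-dioxane-4-carboxylic acid (6S drawn, C3/C4 unassigned) | C[C@H](CCCCCCCCc1ccccc1)C[C@@]1(C)CC(C)(C(=O)O)C(O)(CCO)OO1 | intermediate
24 | (3S,4R,6S)-3-(2-hydroxyethyl)-4,6-dimethyl-6-[(2R)-2-methyl-10-phenyldecyl]-1,2-dioxan-3-ol | C[C@H](CCCCCCCCc1ccccc1)C[C@@]1(C)C[C@@H](C)[C@](O)(CCO)OO1 | intermediate
25 | 2-{(3S,4R,6S)-3-hydroxy-4,6-dimethyl-6-[(2R)-2-methyl-10-phenyldecyl]-1,2-dioxan-3-yl}acetaldehyde | C[C@H](CCCCCCCCc1ccccc1)C[C@@]1(C)C[C@@H](C)[C@](O)(CC=O)OO1 | intermediate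
26 | 2-{(3S,4R,6S)-3-hydroxy-4,6-dimethyl-6-[(2R)-2-methyl-10-phenyldecyl]-1,2-dioxan-3-yl}acetic acid | C[C@H](CCCCCCCCc1ccccc1)C[C@@]1(C)C[C@@H](C)[C@](O)(CC(=O)O)OO1 | target

Total step count: 14.
Longest linear sequence: 9 steps (steps 2–7 and 12–14, from 3 to 26).

Steps most likely to fail

Step 12.
- **What may go wrong:** The hindered tertiary C4 radical may add too slowly to a purely aliphatic alkene. Direct oxygenation at C4, over-oxidation of the C6 radical to the cation, and allylic hydrogen abstraction with autoxidation would then consume both partners.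
- **Fallback:** It sets out from 11 and 20 and comes back at 22. It builds C4–C5 ionically and the peroxide afterwards.
- Alkene 11 is epoxidised (mCPBA, CH2Cl2) to 2-methyl-2-[(2R)-2-methyl-10-phenyldecyl]oxirane F1.
- LiNEt2 isomerises F1, by β-elimination at the methyl group, to (4R)-4-methyl-2-methylidene-12-phenyldodecan-1-ol F2.
- An Appel reaction (CBr4, PPh3) gives [(9R)-11-(bromomethyl)-9-methyldodec-11-en-1-yl]benzene F3.
- C-Alkylation of 20 (K2CO3, DMF) gives 2-(trimethylsilyl)ethyl (6R)-2-{3-[(tert-butyldiphenylsilyl)oxy]propanoyl}-2,6-dimethyl-4-methylidene-14-phenyltetradecanoate F4.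
- Mukaiyama–Isayama peroxidation uses catalytic Co(thd)2 (thd = 2,2,6,6-tetramethylheptane-3,5-dionate), O2 and Et3SiH in 1,2-dichloroethane. Markovnikov hydrogen-atom transfer places the radical at C6 and gives 2-(trimethylsilyl)ethyl (6R)-2-{3-[(tert-butyldiphenylsilyl)oxy]propanoyl}-2,4,6-trimethyl-14-phenyl-4-[(triethylsilyl)peroxy]tetradecanoate F5.
- AcOH/THF/H2O removes the O-silyl group, and hydroperoxide 21 closes to 22.

Step 13.
- **What may go wrong:** Basic fluoride may push the ring-opened forms into irreversible pathways. These are retro-Claisen cleavage of C3–C4 before the ester has gone, β-elimination of the C1 oxygen, and stalled loss of CO2. The C6 epimers may also resolve poorly. 6S material with the wrong C4 configuration can be re-equilibrated through the same enol and separated again.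
- **Fallback:** It sets out from 15 (with 11) and comes back at 24. It replaces fluoride and base by acidolysis.
- Imidazolide 19, made from 15, is condensed under the conditions of step 11 with commercial 3-tert-butoxy-2-methyl-3-oxopropanoic acid. This gives tert-butyl 5-[(tert-butyldiphenylsilyl)oxy]-2-methyl-3-oxopentanoate F6.
- Annulation with 11 as in step 12 gives tert-butyl (6S)-3-{2-[(tert-butyldiphenylsilyl)oxy]ethyl}-3-hydroxy-4,6-dimethyl-6-[(2R)-2-methyl-10-phenyldecyl]-1,2-dioxane-4-carboxylate F7.
- TFA/CH2Cl2 at 0 °C expels isobutene to give the corresponding silyl-protected 1,2-dioxane-4-carboxylic acid F8.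
- F8 loses CO2 in this acidic, non-nucleophilic medium to give (6S)-3-{2-[(tert-butyldiphenylsilyl)oxy]ethyl}-4,6-dimethyl-6-[(2R)-2-methyl-10-phenyldecyl]-1,2-dioxan-3-ol F9. This compound is UV-active and offers a second point for diastereomer separation.
- HF·pyridine in THF then frees C1–OH and gives 24.

Step 14.
- **What may go wrong:** The oxoammonium salt may degrade the ring-opened hydroperoxide. C4 may epimerise. The masked β-keto acid may lose CO2 during oxidation or isolation.
- **Fallback:** It sets out from 24 and comes back at 26. It splits the one-pot four-electron oxidation into two isolated two-electron events with mechanistically unrelated oxidants, so that no nitroxyl species meets the peroxide.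
- NaHCO3-buffered Dess–Martin periodinane in CH2Cl2 stops at aldehyde 25, which is isolated.
- A Pinnick oxidation (NaClO2, NaH2PO4, 2-methylbut-2-ene, tBuOH/H2O, 0 °C) then gives 26 at buffered pH.
- New compounds on this detour: none F0.

Further compounds
F1 | step 12 | 2-methyl-2-[(2R)-2-methyl-10-phenyldecyl]oxirane (both epoxide epimers) | C[C@H](CCCCCCCCc1ccccc1)CC1(C)CO1
F2 | step 12 | (4R)-4-methyl-2-methylidene-12-phenyldodecan-1-ol | C[C@H](CCCCCCCCc1ccccc1)CC(=C)CO
F3 | step 12 | [(9R)-11-(bromomethyl)-9-methyldodec-11-en-1-yl]benzene | C[C@H](CCCCCCCCc1ccccc1)CC(=C)CBr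
F4 | step 12 | 2-(trimethylsilyl)ethyl (6R)-2-{3-[(tert-butyldiphenylsilyl)oxy]propanoyl}-2,6-dimethyl-4-methylidene-14-phenyltetradecanoate | C[C@H](CCCCCCCCc1ccccc1)CC(=C)CC(C)(C(=O)OCC[Si](C)(C)C)C(=O)CCO[Si](c1ccccc1)(c1ccccc1)C(C)(C)C
F5 | step 12 | 2-(trimethylsilyl)ethyl (6R)-2-{3-[(tert-butyldiphenylsilyl)oxy]propanoyl}-2,4,6-trimethyl-14-phenyl-4-[(triethylsilyl)peroxy]tetradecanoate | C[C@H](CCCCCCCCc1ccccc1)CC(C)(OO[Si](CC)(CC)CC)CC(C)(C(=O)OCC[Si](C)(C)C)C(=O)CCO[Si](c1ccccc1)(c1ccccc1)C(C)(C)C
F6 | step 13 | tert-butyl 5-[(tert-butyldiphenylsilyl)oxy]-2-methyl-3-oxopentanoate (racemic) | CC(C(=O)OC(C)(C)C)C(=O)CCO[Si](c1ccccc1)(c1ccccc1)C(C)(C)C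
F7 | step 13 | tert-butyl (6S)-3-{2-[(tert-butyldiphenylsilyl)oxy]ethyl}-3-hydroxy-4,6-dimethyl-6-[(2R)-2-methyl-10-phenyldecyl]-1,2-dioxane-4-carboxylate (6S drawn, 6R co-formed) | C[C@H](CCCCCCCCc1ccccc1)C[C@@]1(C)CC(C)(C(=O)OC(C)(C)C)C(O)(CCO[Si](c2ccccc2)(c2ccccc2)C(C)(C)C)OO1
F8 | step 13 | (6S)-3-{2-[(tert-butyldiphenylsilyl)oxy]ethyl}-3-hydroxy-4,6-dimethyl-6-[(2R)-2-methyl-10-phenyldecyl]-1,2-dioxane-4-carboxylic acid | C[C@H](CCCCCCCCc1ccccc1)C[C@@]1(C)CC(C)(C(=O)O)C(O)(CCO[Si](c2ccccc2)(c2ccccc2)C(C)(C)C)OO1
F9 | step 13 | (6S)-3-{2-[(tert-butyldiphenylsilyl)oxy]ethyl}-4,6-dimethyl-6-[(2R)-2-methyl-10-phenyldecyl]-1,2-dioxan-3-ol (C3/C4 mixture before separation) | C[C@H](CCCCCCCCc1ccccc1)C[C@@]1(C)CC(C)C(O)(CCO[Si](c2ccccc2)(c2ccccc2)C(C)(C)C)OO1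
F0 | step 14 | none | none
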